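Numbering the target as (4S)-4-hydroxy-2-octadecanoylcyclohexane-1,3-dione, the route cuts C4–C5 and C6–C1. What remains, C1–C2–C3–C4 and the C4 oxygen, is drawn as a five-membered lactone (a furan-2(5H)-one) in which the C4 oxygen acylates C1; the key step exploits this 1,4-relationship of hydroxyl oxygen and carbonyl carbon across the six-membered ring. A Michael–Dieckmann annulation of the lactone anion with tert-butyl acrylate inserts C5–C6, expands the ring to the carbocycle and releases the hydroxyl in one operation. A twofold-symmetric (2R,5R)-2,5-dimethylpyrrolidine on C3 controls C4, and the ester carbon is later lost as CO2.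

Key step: step 3

Remark on the chemistry: the ester- or acid-bearing ring carbon of 10, 11 and 12 is a labile β-keto ester (acid) center, expected as an inconsequential epimer/enol mixture and drawn without configuration; the target is drawn as the enol tautomer of the 1,3-dione.

Step 1
Reactants: 1 tetronic acid (4-hydroxyfuran-2(5H)-one); 2 (2R,5R)-2,5-dimethylpyrrolidine
Product: 3 4-[(2R,5R)-2,5-dimethylpyrrolidin-1-yl]furan-2(5H)-one
Conditions: PhMe, AcOH (cat.), reflux, Dean–Stark
Reagents that add atoms: none
Why: Acid-catalysed condensation of the cyclic 1,3-dicarbonyl enol with a secondary amine (enaminone formation) should give the vinylogous carbamate, driven by azeotropic removal of water, with the two stereocenters of 2 carried through unchanged.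

Step 2
Reactants: 3 4-[(2R,5R)-2,5-dimethylpyrrolidin-1-yl]furan-2(5H)-one; 4 octadecanoyl chloride
Product: 5 4-[(2R,5R)-2,5-dimethylpyrrolidin-1-yl]-3-octadecanoylfuran-2(5H)-one
Conditions: pyridine, DMAP (cat.), CH2Cl2, 0 → 40 °C
Reagents that add atoms: none
Why: The enamine β-carbon C3 of the vinylogous carbamate should be acylated by the acid chloride (Stork-type enamine C-acylation, as practised on β-aminoacrylates), and loss of HCl to pyridine restores the conjugated push-pull system.

Step 3
Reactants: 5 4-[(2R,5R)-2,5-dimethylpyrrolidin-1-yl]-3-octadecanoylfuran-2(5H)-one; 6 tert-butyl acrylate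
Product: 10 tert-butyl (5S)-4-[(2R,5R)-2,5-dimethylpyrrolidin-1-yl]-5-hydroxy-3-octadecanoyl-2-oxocyclohex-3-ene-1-carboxylate, via lithium furanolate 7 (not isolated), via Michael-adduct enolate 8 (not isolated), via bridged alkoxide 9 (not isolated)
Conditions: LiN(SiMe3)2 (1.1 equiv), THF, −78 °C; then 6 (slow addition), −78 → 0 °C; aq NH4Cl
Reagents that add atoms: none
Why: Proposed new method: LiN(SiMe3)2 should remove the ring C5–H of 5 to give the aromatic 2-oxidofuran 7, which adds through C5 to the β-carbon of 6 to give ester enolate 8; its carbanion then attacks the lactone carbonyl to give the oxa-bridged tetrahedral alkoxide 9, whose collapse breaks the ring C–O bond so that the former lactone oxygen becomes the C5 hydroxyl and the former lactone carbon the C2 ketone of 10 (Michael–Dieckmann sequence). The closest known reaction type is the Hauser–Kraus annulation of phthalide anions with acrylates, here transferred to a non-aromatic 4-aminofuranone that carries no leaving group at the anionic carbon, so the carbinol survives. The carbocycle closes by a 6-exo-trig acyl substitution, and the competing aldol onto the octadecanoyl ketone is excluded because it would require a bridgehead alkene in a bicyclo[3.2.1] skeleton. The new stereocenter is controlled by the twofold-symmetric pyrrolidine: the methyl group next to C5 shields one face of the planar anion, so the acrylate should enter anti to it and give the (S) configuration. Because 8 keeps an acidic C5–H and the Michael addition is reversible, a minor epimer can return to 7 until the irreversible ring closure, itself easier with the side chain anti to that methyl, funnels the mixture into one configuration. The step needs C5 over side-chain deprotonation and γ- over α-attack, which the greater stability of the conjugated furanolate under an equilibrating amide base and the fully substituted C3 should secure.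

Step 4
Reactants: 10 tert-butyl (5S)-4-[(2R,5R)-2,5-dimethylpyrrolidin-1-yl]-5-hydroxy-3-octadecanoyl-2-oxocyclohex-3-ene-1-carboxylate
Product: 13 (6S)-3,6-dihydroxy-2-octadecanoylcyclohex-2-en-1-one (target CNP0110148.1), via keto acid 11 (not isolated), via trione acid 12 (not isolated)
Conditions: CF3CO2H/CH2Cl2, 0 °C → rt; evaporate; then THF/1 M aq HCl, 40 °C
Reagents that add atoms: water, O
Why: Acidolysis of the tert-butyl ester should give 11, aqueous acid then hydrolyses the tertiary 2-acyl enaminone to 12 with release of auxiliary 2, and the β-keto acid decarboxylates on gentle warming as in classical cyclohexane-1,3-dione syntheses, none of which touches the C–O stereocenter.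

Compound list
1 | tetronic acid (4-hydroxyfuran-2(5H)-one) | OC1=CC(=O)OC1 | starting material
2 | (2R,5R)-2,5-dimethylpyrrolidine (trans) | C[C@@H]1CC[C@@H](C)N1 | starting material
3 | 4-[(2R,5R)-2,5-dimethylpyrrolidin-1-yl]furan-2(5H)-one | O=C1OCC(N2[C@H](C)CC[C@H]2C)=C1 | intermediate
4 | octadecanoyl chloride (stearoyl chloride) | CCCCCCCCCCCCCCCCCC(=O)Cl | starting material
5 | 4-[(2R,5R)-2,5-dimethylpyrrolidin-1-yl]-3-octadecanoylfuran-2(5H)-one | CCCCCCCCCCCCCCCCCC(=O)C1=C(N2[C@H](C)CC[C@H]2C)COC1=O | intermediate
6 | tert-butyl acrylate | C=CC(=O)OC(C)(C)C | starting material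
7 | lithium 4-[(2R,5R)-2,5-dimethylpyrrolidin-1-yl]-3-octadecanoylfuran-2-olate | [Li+].[O-]c1occ(N2[C@H](C)CC[C@H]2C)c1C(=O)CCCCCCCCCCCCCCCCC | intermediate (not isolated)
8 | lithium enolate of tert-butyl 3-[(2S)-3-[(2R,5R)-2,5-dimethylpyrrolidin-1-yl]-4-octadecanoyl-5-oxo-2,5-dihydrofuran-2-yl]propanoate | CCCCCCCCCCCCCCCCCC(=O)C1=C(N2[C@H](C)CC[C@H]2C)[C@H](CC=C([O-])OC(C)(C)C)OC1=O.[Li+] | intermediate (not isolated)
9 | lithium (1R,4S)-2-(tert-butoxycarbonyl)-5-[(2R,5R)-2,5-dimethylpyrrolidin-1-yl]-6-octadecanoyl-7-oxabicyclo[2.2.1]hept-5-en-1-olate (C2 epimers) | [Li+].[O-][C@@]12O[C@@H](CC1C(=O)OC(C)(C)C)C(N3[C@H](C)CC[C@H]3C)=C2C(=O)CCCCCCCCCCCCCCCCC | intermediate (not isolated)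
10 | tert-butyl (5S)-4-[(2R,5R)-2,5-dimethylpyrrolidin-1-yl]-5-hydroxy-3-octadecanoyl-2-oxocyclohex-3-ene-1-carboxylate (C1 epimers) | CCCCCCCCCCCCCCCCCC(=O)C1=C(N2[C@H](C)CC[C@H]2C)[C@@H](O)CC(C(=O)OC(C)(C)C)C1=O | intermediate
11 | (5S)-4-[(2R,5R)-2,5-dimethylpyrrolidin-1-yl]-5-hydroxy-3-octadecanoyl-2-oxocyclohex-3-ene-1-carboxylic acid (C1 epimers) | CCCCCCCCCCCCCCCCCC(=O)C1=C(N2[C@H](C)CC[C@H]2C)[C@@H](O)CC(C(=O)O)C1=O | intermediate (not isolated)
12 | (5S)-5-hydroxy-3-octadecanoyl-2,4-dioxocyclohexane-1-carboxylic acid (drawn as an enol, C1 epimers) | CCCCCCCCCCCCCCCCCC(=O)C1=C(O)C(C(=O)O)C[C@H](O)C1=O | intermediate (not isolated)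
13 | (6S)-3,6-dihydroxy-2-octadecanoylcyclohex-2-en-1-one, the enol form of (4S)-4-hydroxy-2-octadecanoylcyclohexane-1,3-dione | CCCCCCCCCCCCCCCCCC(=O)C1=C(O)CC[C@H](O)C1=O | target

Total step count: 4
Longest linear sequence: 4 steps (1 → 3 → 5 → 10 → 13)

Steps most likely to fail

Step 3 (key step, proposed new method). The anion may form or react at the α-carbon of the octadecanoyl chain instead of ring C5. The acrylate may oligomerise anionically. The sequence may stall at the Michael adduct if the enaminone-deactivated lactone carbonyl resists ring closure, and facial discrimination may be eroded if the 3-acyl group twists the pyrrolidine out of conjugation. The fallback replaces the anionic annulation by a cycloaddition of known type and sets out from furanone F7, made by the method of steps 1 and 2 from the trans-2,5-dimethylpyrrolidine enantiomer that delivers the (1S,4S) cycloadduct. Soft enolisation with tBuMe2SiOSO2CF3 and Et3N in CH2Cl2 should give tert-butyl-dimethylsilyl ketene acetal 2-[(tert-butyldimethylsilyl)oxy]-4-(trans-2,5-dimethylpyrrolidin-1-yl)-3-octadecanoylfuran F1. A Diels–Alder reaction of this 2-silyloxyfuran with 6 (PhMe, rt to 60 °C, ZnCl2 if needed), anti to the shielding methyl group, should give the oxa-bridged silyl ketal tert-butyl (1S,4S)-1-[(tert-butyldimethylsilyl)oxy]-5-(trans-2,5-dimethylpyrrolidin-1-yl)-6-octadecanoyl-7-oxabicyclo[2.2.1]hept-5-ene-2-carboxylate F2. Desilylation with Bu4NF/AcOH in THF at 0 °C should open the oxygen bridge to give F8, with which the route is rejoined at step 4.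

Step 2. Acylation may occur on oxygen or not at all, because the 2,5-dimethylpyrrolidine crowds C3, and the acid chloride may be diverted to its ketene. The fallback builds the acyl group on a methyl enol ether first and sets out from 1. O-Methylation (Me2SO4, K2CO3, acetone) should give 4-methoxyfuran-2(5H)-one F3. Lithiation at the vinylic C3 with LiN(iPr)2 in THF at −78 °C and addition to octadecanal should give racemic carbinol 3-(1-hydroxyoctadecyl)-4-methoxyfuran-2(5H)-one F4. Oxidation with Dess–Martin periodinane should give 4-methoxy-3-octadecanoylfuran-2(5H)-one F5. Addition–elimination of amine 2 at the doubly activated C4 (MeCN, rt to 50 °C) then displaces methanol, and the route is rejoined at 5.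

Step 4. In acid the O-protonated enaminone is an α-hydroxy iminium ion, so the carbinol carbon may epimerise through the enaminol before the amine is lost, or water may be eliminated towards an aromatic ring. The fallback removes the auxiliary under basic conditions first and sets out from 10. LiOH in THF/H2O at rt should add hydroxide to the doubly activated enaminone carbon and expel 2, giving after acidification tert-butyl (5S)-5-hydroxy-3-octadecanoyl-2,4-dioxocyclohexane-1-carboxylate F6, in which the trione is a stable enol(ate) and no iminium ion is present. Brief treatment with CF3CO2H in CH2Cl2 and gentle warming then cleaves the ester and decarboxylates through 12, and the route is rejoined at 13.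

Further compounds
F1 | step 3 | 2-[(tert-butyldimethylsilyl)oxy]-4-(trans-2,5-dimethylpyrrolidin-1-yl)-3-octadecanoylfuran (the SMILES of F1, F2, F7 and F8 omit the configuration of the auxiliary) | CC(C)(C)[Si](C)(C)Oc1occ(N2C(C)CCC2C)c1C(=O)CCCCCCCCCCCCCCCCC
F2 | step 3 | tert-butyl (1S,4S)-1-[(tert-butyldimethylsilyl)oxy]-5-(trans-2,5-dimethylpyrrolidin-1-yl)-6-octadecanoyl-7-oxabicyclo[2.2.1]hept-5-ene-2-carboxylate (C2 epimers) | CC(C)(C)[Si](C)(C)O[C@@]12O[C@@H](CC1C(=O)OC(C)(C)C)C(N3C(C)CCC3C)=C2C(=O)CCCCCCCCCCCCCCCCC
F3 | step 2 | 4-methoxyfuran-2(5H)-one | COC1=CC(=O)OC1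
F4 | step 2 | 3-(1-hydroxyoctadecyl)-4-methoxyfuran-2(5H)-one (racemic carbinol) | CCCCCCCCCCCCCCCCCC(O)C1=C(OC)COC1=O
F5 | step 2 | 4-methoxy-3-octadecanoylfuran-2(5H)-one | CCCCCCCCCCCCCCCCCC(=O)C1=C(OC)COC1=O
F6 | step 4 | tert-butyl (5S)-5-hydroxy-3-octadecanoyl-2,4-dioxocyclohexane-1-carboxylate (drawn as an enol, C1 epimers) | CCCCCCCCCCCCCCCCCC(=O)C1=C(O)C(C(=O)OC(C)(C)C)C[C@H](O)C1=O
F7 | step 3 | 4-(trans-2,5-dimethylpyrrolidin-1-yl)-3-octadecanoylfuran-2(5H)-one (one enantiomer) | CCCCCCCCCCCCCCCCCC(=O)C1=C(N2C(C)CCC2C)COC1=O
F8 | step 3 | tert-butyl (5S)-4-(trans-2,5-dimethylpyrrolidin-1-yl)-5-hydroxy-3-octadecanoyl-2-oxocyclohex-3-ene-1-carboxylate (C1 epimers) | CCCCCCCCCCCCCCCCCC(=O)C1=C(N2C(C)CCC2C)[C@@H](O)CC(C(=O)OC(C)(C)C)C1=O
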